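Ring C of the flavonol is disconnected at O1–C8a, C4–C4a and O1–C2, which turns ring A into an aryne and the remainder into an arylpropiolic acid. The key step exploits the C4a–C8a edge of ring A, whose neighbours differ: C5 carries the free hydroxyl and C8 a methoxy group. An aryne across C4a–C8a with a triflate on C5 (masked 5-OH and regiodirector) should accept the carboxylate oxygen at C8a and the acyl carbon at C4a, and the phenoxide then closes ring C on the ynone, all in one operation. Its precursor is a catechol bis-triflate silylated between a triflate and a methoxy group. C3 hydroxylation and triflate hydrolysis complete the synthesis.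

Key step: step 7

Remark on the chemistry: the target is achiral; the only chiral species is the transient epoxide of step 8, which forms as a racemate and loses both stereocenters in the same flask.

Step 1
Reactants: 1 2-hydroxy-4,5-dimethoxybenzaldehyde
Product: 3 4,5-dimethoxybenzene-1,2-diol, via 2-hydroxy-4,5-dimethoxyphenyl formate 2 (not isolated)
Conditions: H2O2 (30% aq.), NaOH (aq.), THF, 0 °C → rt, N2; then aq. Na2SO3, 1 M HCl
Reagents that add atoms: hydrogen peroxide, OO
Why: Dakin oxidation, in which hydroperoxide adds to the aldehyde ortho to the phenoxide, the electron-rich aryl group migrates to oxygen and the formate is hydrolysed in the alkaline medium, while inert gas and a reductive acidic work-up protect the oxidisable catechol.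

Step 2
Reactants: 3 4,5-dimethoxybenzene-1,2-diol
Product: 4 4,5-dimethoxy-1,2-phenylene bis(N,N-diethylcarbamate)
Conditions: ClC(O)NEt2 (2.5 equiv), K2CO3, MeCN, reflux, N2
Reagents that add atoms: N,N-diethylcarbamoyl chloride, CCN(CC)C(Cl)=O
Why: O-Carbamoylation of both phenols (acyl substitution) installs the directing groups for metalation and keeps the molecule symmetric, so the two free ring positions are equivalent.

Step 3
Reactants: 4 4,5-dimethoxy-1,2-phenylene bis(N,N-diethylcarbamate)
Product: 6 4,5-dimethoxy-3-(trimethylsilyl)-1,2-phenylene bis(N,N-diethylcarbamate), via 2,3-bis[(diethylcarbamoyl)oxy]-5,6-dimethoxyphenyllithium 5 (not isolated)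
Conditions: s-BuLi (1.1 equiv), TMEDA, THF, −78 °C; then Me3SiCl, −78 °C → rt
Reagents that add atoms: chlorotrimethylsilane, C[Si](C)(C)Cl
Why: Directed ortho-metalation, in which the carbamate and the neighbouring methoxy group jointly direct lithiation to the carbon between them (the other free position is equivalent by symmetry), the aryllithium resists the anionic ortho-Fries shift at −78 °C, and one equivalent of base limits the reaction to monosilylation.

Step 4
Reactants: 6 4,5-dimethoxy-3-(trimethylsilyl)-1,2-phenylene bis(N,N-diethylcarbamate)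
Product: 7 4,5-dimethoxy-3-(trimethylsilyl)benzene-1,2-diol
Conditions: LiAlH4, THF, 0 °C → reflux, Ar; then EtOAc, degassed 10% aq. citric acid, 0 °C
Reagents that add atoms: none
Why: Reductive cleavage of aryl O-carbamates by hydride addition to the carbamate carbonyl and expulsion of the aryloxide should free both phenols without touching the aryl–silicon bond, and the mild, air-free acidic work-up avoids protodesilylation and quinone formation.

Step 5
Reactants: 7 4,5-dimethoxy-3-(trimethylsilyl)benzene-1,2-diol
Product: 8 4,5-dimethoxy-3-(trimethylsilyl)-1,2-phenylene bis(trifluoromethanesulfonate)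
Conditions: Tf2O (2.4 equiv), pyridine, CH2Cl2, 0 °C → rt
Reagents that add atoms: trifluoromethanesulfonic anhydride, O=S(=O)(OS(=O)(=O)C(F)(F)F)C(F)(F)F
Why: O-Sulfonylation of both phenols with triflic anhydride and pyridine is the usual last step toward ortho-silylaryl triflates, and the buffered medium spares the C–Si bond.

Step 6
Reactants: 9 5-ethynyl-1,2,3-trimethoxybenzene
Product: 11 3-(3,4,5-trimethoxyphenyl)prop-2-ynoic acid, via lithium (3,4,5-trimethoxyphenyl)acetylide 10 (not isolated)
Conditions: n-BuLi, THF, −78 °C; then CO2, −78 °C → rt; then 1 M HCl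
Reagents that add atoms: carbon dioxide, O=C=O
Why: Deprotonation of the terminal alkyne and carboxylation of the lithium acetylide with CO2 should give the propiolic acid after acidification.

Step 7
Reactants: 8 4,5-dimethoxy-3-(trimethylsilyl)-1,2-phenylene bis(trifluoromethanesulfonate); 11 3-(3,4,5-trimethoxyphenyl)prop-2-ynoic acid
Product: 14 7,8-dimethoxy-4-oxo-2-(3,4,5-trimethoxyphenyl)-4H-chromen-5-yl trifluoromethanesulfonate, via 2,3-didehydro-4,5-dimethoxyphenyl trifluoromethanesulfonate 12 (not isolated), via 3-hydroxy-4,5-dimethoxy-2-[3-(3,4,5-trimethoxyphenyl)prop-2-ynoyl]phenyl trifluoromethanesulfonate 13 (not isolated)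
Conditions: CsF (4 equiv), THF (0.02 M), 125 °C, sealed tube
Reagents that add atoms: none
Why: Proposed new method: fluoride attacks silicon at C8a and the aryl anion expels the only adjacent triflate (on C4a) to give aryne 12 across C4a–C8a; the cesium carboxylate of 11 adds through oxygen at C8a, the C4a anion attacks the ester carbonyl through a four-membered alkoxide that opens to the ortho-acylphenoxide of 13 (net insertion of the aryne into the acid C–O bond), and ring closure followed by protonation at C3 gives 14. The closest known reactions are the fluoride-induced insertion of simple arynes into the C–O bond of carboxylic acids, which delivers flavones from 3-arylpropiolic acids, and nucleophile additions to 3-(triflyloxy)arynes, which place the nucleophile on the aryne carbon remote from the triflate; neither has been shown for an aryne flanked by a triflate on one side and a methoxy group on the other. Ring C is closed by 6-endo-dig oxa-Michael addition of the C8a phenoxide to the ynone, favoured over 5-exo-dig closure in an aprotic medium, and no stereocenter is formed. The step needs O–C8a regioselectivity: the triflyloxy group at C5 is the stronger sigma-acceptor and should polarise the aryne so that negative charge builds at C4a, overriding the weaker opposing pull of the 8-methoxy group. It also needs acyl capture to outrun beta-elimination of the C5 triflate from the C4a anion, which the intramolecular four-centre acyl transfer and the dilute medium poor in proton donors should favour. Placing silicon on C8a, where only one triflate is adjacent, secures a single aryne.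

Step 8
Reactants: 14 7,8-dimethoxy-4-oxo-2-(3,4,5-trimethoxyphenyl)-4H-chromen-5-yl trifluoromethanesulfonate
Product: 16 3-hydroxy-7,8-dimethoxy-4-oxo-2-(3,4,5-trimethoxyphenyl)-4H-chromen-5-yl trifluoromethanesulfonate, via rac-2,3-epoxy-7,8-dimethoxy-4-oxo-2-(3,4,5-trimethoxyphenyl)-2,3-dihydro-4H-chromen-5-yl trifluoromethanesulfonate 15 (not isolated)
Conditions: DMDO (acetone), CH2Cl2, 0 °C → rt, dark; evaporate; then p-TsOH·H2O (cat.), CH2Cl2, rt
Reagents that add atoms: dimethyldioxirane, CC1(C)OO1
Why: Electrophilic epoxidation of the enol-ether-like C2=C3 bond by the dioxirane, then acid-catalysed opening at C2 (cation stabilised by O1 and the aryl group) with loss of the C3 proton, is the established flavone-to-flavonol conversion, the triflate keeping ring A electron-poor toward the oxidant and the two stereocenters of the racemic cis-fused epoxide vanishing on opening.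

Step 9
Reactants: 16 3-hydroxy-7,8-dimethoxy-4-oxo-2-(3,4,5-trimethoxyphenyl)-4H-chromen-5-yl trifluoromethanesulfonate
Product: 17 3,5-dihydroxy-7,8-dimethoxy-2-(3,4,5-trimethoxyphenyl)-4H-chromen-4-one (3,5-dihydroxy-7,8,3',4',5'-pentamethoxyflavone)
Conditions: Et4NOH (aq., 3 equiv), 1,4-dioxane, rt, Ar; then 1 M HCl
Reagents that add atoms: none
Why: Hydrolysis of the aryl triflate by hydroxide attack at sulfur (S–O cleavage, aided by the peri carbonyl) should free the 5-OH with its original oxygen, while the deprotonated 3-hydroxychromone resists ring opening and exclusion of air avoids oxidation of the flavonolate.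

Compound list
1 | 2-hydroxy-4,5-dimethoxybenzaldehyde | COc1cc(O)c(C=O)cc1OC | starting material
2 | 2-hydroxy-4,5-dimethoxyphenyl formate | O=COc1cc(OC)c(OC)cc1O | intermediate
3 | 4,5-dimethoxybenzene-1,2-diol | COc1cc(O)c(O)cc1OC | intermediate
4 | 4,5-dimethoxy-1,2-phenylene bis(N,N-diethylcarbamate) | CCN(CC)C(=O)Oc1cc(OC)c(OC)cc1OC(=O)N(CC)CC | intermediate
5 | 2,3-bis[(diethylcarbamoyl)oxy]-5,6-dimethoxyphenyllithium | [Li]c1c(OC)c(OC)cc(OC(=O)N(CC)CC)c1OC(=O)N(CC)CC | intermediate
6 | 4,5-dimethoxy-3-(trimethylsilyl)-1,2-phenylene bis(N,N-diethylcarbamate) | CCN(CC)C(=O)Oc1cc(OC)c(OC)c([Si](C)(C)C)c1OC(=O)N(CC)CC | intermediate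
7 | 4,5-dimethoxy-3-(trimethylsilyl)benzene-1,2-diol | COc1cc(O)c(O)c([Si](C)(C)C)c1OC | intermediate
8 | 4,5-dimethoxy-3-(trimethylsilyl)-1,2-phenylene bis(trifluoromethanesulfonate) | COc1cc(OS(=O)(=O)C(F)(F)F)c(OS(=O)(=O)C(F)(F)F)c([Si](C)(C)C)c1OC | intermediate
9 | 5-ethynyl-1,2,3-trimethoxybenzene | C#Cc1cc(OC)c(OC)c(OC)c1 | starting material
10 | lithium (3,4,5-trimethoxyphenyl)acetylide | [Li]C#Cc1cc(OC)c(OC)c(OC)c1 | intermediate
11 | 3-(3,4,5-trimethoxyphenyl)prop-2-ynoic acid | COc1cc(C#CC(=O)O)cc(OC)c1OC | intermediate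
12 | 2,3-didehydro-4,5-dimethoxyphenyl trifluoromethanesulfonate (aryne; the triple bond becomes C4a–C8a of ring A) | COC1=C(OC)C#CC(OS(=O)(=O)C(F)(F)F)=C1 | intermediate
13 | 3-hydroxy-4,5-dimethoxy-2-[3-(3,4,5-trimethoxyphenyl)prop-2-ynoyl]phenyl trifluoromethanesulfonate (present as its cesium phenoxide) | COc1cc(C#CC(=O)c2c(O)c(OC)c(OC)cc2OS(=O)(=O)C(F)(F)F)cc(OC)c1OC | intermediate
14 | 7,8-dimethoxy-4-oxo-2-(3,4,5-trimethoxyphenyl)-4H-chromen-5-yl trifluoromethanesulfonate | COc1cc(-c2cc(=O)c3c(OS(=O)(=O)C(F)(F)F)cc(OC)c(OC)c3o2)cc(OC)c1OC | intermediate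
15 | rac-2,3-epoxy-7,8-dimethoxy-4-oxo-2-(3,4,5-trimethoxyphenyl)-2,3-dihydro-4H-chromen-5-yl trifluoromethanesulfonate (oxirane cis-fused to the pyranone ring; racemate; one enantiomer drawn) | COc1cc(cc(OC)c1OC)[C@@]12O[C@@H]1C(=O)c1c(OS(=O)(=O)C(F)(F)F)cc(OC)c(OC)c1O2 | intermediate
16 | 3-hydroxy-7,8-dimethoxy-4-oxo-2-(3,4,5-trimethoxyphenyl)-4H-chromen-5-yl trifluoromethanesulfonate | COc1cc(-c2oc3c(OC)c(OC)cc(OS(=O)(=O)C(F)(F)F)c3c(=O)c2O)cc(OC)c1OC | intermediate
17 | 3,5-dihydroxy-7,8-dimethoxy-2-(3,4,5-trimethoxyphenyl)-4H-chromen-4-one | COc1cc(-c2oc3c(OC)c(OC)cc(O)c3c(=O)c2O)cc(OC)c1OC | target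

Total step count: 9. Longest linear sequence: 8 steps (steps 1–5, then 7–9); step 6 is a one-step side branch.

Steps most likely to fail

For step 7 (the key step), three processes may intervene:
- loss of the C5 triflate from the C4a aryl anion before acyl transfer, which would lead to a second aryne and oligomers;
- addition of the carboxylate in the opposite orientation, with oxygen at C4a;
- protonation of the anion, which stops at the O-aryl ester.

The fallback uses known chemistry, sets out from 11 and returns at 14. Oxalyl chloride with catalytic DMF (CH2Cl2, 0 °C) should convert 11 into 3-(3,4,5-trimethoxyphenyl)prop-2-ynoyl chloride F1. Friedel–Crafts acylation of commercial 1,2,3,5-tetramethoxybenzene (COc1cc(OC)c(OC)c(OC)c1) with F1 and AlCl3 (CH2Cl2, 0 °C → rt) can occur at only one kind of ring position and should give 1-(2,3,4,6-tetramethoxyphenyl)-3-(3,4,5-trimethoxyphenyl)prop-2-yn-1-one F2 (not isolated). In the same flask the aluminium chelate should cleave the methoxy group lying between the ketone and the 3-methoxy group, as is usual for acyl derivatives of this arene, to give 1-(2-hydroxy-3,4,6-trimethoxyphenyl)-3-(3,4,5-trimethoxyphenyl)prop-2-yn-1-one F3. K2CO3 in acetone should close ring C by 6-endo-dig addition to 5,7,8-trimethoxy-2-(3,4,5-trimethoxyphenyl)-4H-chromen-4-one F4. BCl3 (CH2Cl2, −78 → 0 °C) should remove only the chelated peri methyl group at C5 to give 5-hydroxy-7,8-dimethoxy-2-(3,4,5-trimethoxyphenyl)-4H-chromen-4-one F5. Tf2O and pyridine then give 14.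

For step 8, oxygen transfer to the electron-poor C2=C3 bond may be slow, the dioxirane may oxidise the trimethoxyphenyl ring, or the epoxide may open toward ring-contracted products. The fallback replaces electrophilic oxygen transfer by deprotonation, borylation and oxidation; it sets out from 14 and returns at 17. Et4NOH in dioxane should cleave the triflate at the base-tolerant flavone stage to 5-hydroxy-7,8-dimethoxy-2-(3,4,5-trimethoxyphenyl)-4H-chromen-4-one F6 (identical with F5). MOMCl and i-Pr2NEt should give 7,8-dimethoxy-5-(methoxymethoxy)-2-(3,4,5-trimethoxyphenyl)-4H-chromen-4-one F7. LiN(i-Pr)2 (THF, −78 °C) should deprotonate C3 next to the carbonyl, and B(OMe)3 should trap the anion as dimethyl [7,8-dimethoxy-5-(methoxymethoxy)-4-oxo-2-(3,4,5-trimethoxyphenyl)-4H-chromen-3-yl]boronate F8 (not isolated). Oxidation in the same flask with H2O2 and AcOH should give 3-hydroxy-7,8-dimethoxy-5-(methoxymethoxy)-2-(3,4,5-trimethoxyphenyl)-4H-chromen-4-one F9. HCl in MeOH removes the acetal and gives 17.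

For step 4, reductive cleavage of the carbamate flanked by silicon may stay incomplete, and the electron-rich silylcatechol may be oxidised by air during the aluminium work-up. The fallback changes the directing group to one that is removed by mild base and triflated in the same flask; it sets out from 3 and returns at 8.
- Isopropyl isocyanate with catalytic Et3N (CH2Cl2) should give 4,5-dimethoxy-1,2-phenylene bis(N-isopropylcarbamate) F10.
- TBSOTf and TMEDA (Et2O, 0 °C → rt) should block both N–H groups as 4,5-dimethoxy-1,2-phenylene bis[N-(tert-butyldimethylsilyl)-N-isopropylcarbamate] F11 (not isolated).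
- n-BuLi and TMEDA (−78 °C), then Me3SiCl, should give 4,5-dimethoxy-3-(trimethylsilyl)-1,2-phenylene bis[N-(tert-butyldimethylsilyl)-N-isopropylcarbamate] F12 (not isolated).
- Aqueous NaHSO4 work-up should leave 4,5-dimethoxy-3-(trimethylsilyl)-1,2-phenylene bis(N-isopropylcarbamate) F13.
- DBU and Et2NH (MeCN, 40 °C) should cleave both carbamates by E1cB loss of isopropyl isocyanate, which the amine traps, leaving 7 as its salt in the flask. PhNTf2 added to the same flask should then give 8, so that 7 never meets air.

Further compounds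
F1 | step 7 | 3-(3,4,5-trimethoxyphenyl)prop-2-ynoyl chloride | COc1cc(C#CC(Cl)=O)cc(OC)c1OC
F2 | step 7 | 1-(2,3,4,6-tetramethoxyphenyl)-3-(3,4,5-trimethoxyphenyl)prop-2-yn-1-one | COc1cc(C#CC(=O)c2c(OC)cc(OC)c(OC)c2OC)cc(OC)c1OC
F3 | step 7 | 1-(2-hydroxy-3,4,6-trimethoxyphenyl)-3-(3,4,5-trimethoxyphenyl)prop-2-yn-1-one | COc1cc(C#CC(=O)c2c(OC)cc(OC)c(OC)c2O)cc(OC)c1OC
F4 | step 7 | 5,7,8-trimethoxy-2-(3,4,5-trimethoxyphenyl)-4H-chromen-4-one | COc1cc(-c2cc(=O)c3c(OC)cc(OC)c(OC)c3o2)cc(OC)c1OC
F5 | step 7 | 5-hydroxy-7,8-dimethoxy-2-(3,4,5-trimethoxyphenyl)-4H-chromen-4-one | COc1cc(-c2cc(=O)c3c(O)cc(OC)c(OC)c3o2)cc(OC)c1OC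
F6 | step 8 | 5-hydroxy-7,8-dimethoxy-2-(3,4,5-trimethoxyphenyl)-4H-chromen-4-one | COc1cc(-c2cc(=O)c3c(O)cc(OC)c(OC)c3o2)cc(OC)c1OC
F7 | step 8 | 7,8-dimethoxy-5-(methoxymethoxy)-2-(3,4,5-trimethoxyphenyl)-4H-chromen-4-one | COCOc1cc(OC)c(OC)c2oc(-c3cc(OC)c(OC)c(OC)c3)cc(=O)c12
F8 | step 8 | dimethyl [7,8-dimethoxy-5-(methoxymethoxy)-4-oxo-2-(3,4,5-trimethoxyphenyl)-4H-chromen-3-yl]boronate | COCOc1cc(OC)c(OC)c2oc(-c3cc(OC)c(OC)c(OC)c3)c(B(OC)OC)c(=O)c12
F9 | step 8 | 3-hydroxy-7,8-dimethoxy-5-(methoxymethoxy)-2-(3,4,5-trimethoxyphenyl)-4H-chromen-4-one | COCOc1cc(OC)c(OC)c2oc(-c3cc(OC)c(OC)c(OC)c3)c(O)c(=O)c12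
F10 | step 4 | 4,5-dimethoxy-1,2-phenylene bis(N-isopropylcarbamate) | CC(C)NC(=O)Oc1cc(OC)c(OC)cc1OC(=O)NC(C)C
F11 | step 4 | 4,5-dimethoxy-1,2-phenylene bis[N-(tert-butyldimethylsilyl)-N-isopropylcarbamate] | CC(C)N([Si](C)(C)C(C)(C)C)C(=O)Oc1cc(OC)c(OC)cc1OC(=O)N(C(C)C)[Si](C)(C)C(C)(C)C
F12 | step 4 | 4,5-dimethoxy-3-(trimethylsilyl)-1,2-phenylene bis[N-(tert-butyldimethylsilyl)-N-isopropylcarbamate] | CC(C)N([Si](C)(C)C(C)(C)C)C(=O)Oc1cc(OC)c(OC)c([Si](C)(C)C)c1OC(=O)N(C(C)C)[Si](C)(C)C(C)(C)C
F13 | step 4 | 4,5-dimethoxy-3-(trimethylsilyl)-1,2-phenylene bis(N-isopropylcarbamate) | CC(C)NC(=O)Oc1cc(OC)c(OC)c([Si](C)(C)C)c1OC(=O)NC(C)C
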